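The route rests on disconnecting the C3–C4 bond of ring C. The C4 ketone sits 1,3 to the C2–H stereocentre, which carries O1 and ring B, and C3 is an unsubstituted methylene; this pattern maps onto a formyl group on ring A and an aryl 1-arylvinyl ether, O1–C2(ring B)=C3H2. A rhodium-catalysed enantioselective intramolecular hydroacylation joins the formyl carbon to the terminal alkene carbon, closing the pyranone ring and setting C2 in one atom-economic isomerisation of the achiral aldehyde 2-{[1-(3,4-dimethoxyphenyl)ethenyl]oxy}-4,5,6-trimethoxybenzaldehyde. This precursor is assembled in three steps by aryl ester formation, ester methylenation and directed ortho-lithiation/formylation.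

Key step: step 4

Remark: the ligand antipode that delivers the (2S) sense would be assigned in a first run.

Step 1
Reactants: 1 3,4,5-trimethoxyphenol; 2 3,4-dimethoxybenzoyl chloride
Product: 3 3,4,5-trimethoxyphenyl 3,4-dimethoxybenzoate
Conditions: Et3N, 4-(dimethylamino)pyridine (cat.), CH2Cl2, 0 °C to rt
Reagents that add atoms: none
Why: Nucleophile-catalysed acylation (esterification of a phenol by an aroyl chloride) is fast at the unhindered phenol and touches none of the methyl ethers.

Step 2
Reactants: 3 3,4,5-trimethoxyphenyl 3,4-dimethoxybenzoate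
Product: 4 1,2-dimethoxy-4-[1-(3,4,5-trimethoxyphenoxy)ethenyl]benzene
Conditions: Cp2TiMe2 (2.5 equiv), toluene, 70 °C, dark; filtration through basic alumina
Reagents that add atoms: dimethyltitanocene Cp2TiMe2, C[Ti](C)(C1C=CC=C1)C1C=CC=C1 (cyclopentadienyl rings drawn σ-bound)
Why: Petasis methylenation: Cp2TiMe2 loses methane on heating to give the titanocene methylidene, which adds across the ester C=O in a [2+2] cycloaddition and cycloreverts to the 1-aryloxy-1-arylethene and titanocene oxide, a known conversion of aryl benzoates that runs without acid and so spares the acid-labile enol ether.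

Step 3
Reactants: 4 1,2-dimethoxy-4-[1-(3,4,5-trimethoxyphenoxy)ethenyl]benzene
Product: 7 2-{[1-(3,4-dimethoxyphenyl)ethenyl]oxy}-4,5,6-trimethoxybenzaldehyde, via aryllithium 5 (not isolated), via lithium amino alkoxide 6 (not isolated)
Conditions: n-BuLi (1.1 equiv), THF, −40 to 0 °C; then DMF, −78 °C to rt; then H2O
Reagents that add atoms: n-butyllithium, [Li]CCCC (lithium carried only in 5 and 6); N,N-dimethylformamide, CN(C)C=O
Why: Directed ortho-metalation and formylation with DMF: the ring A hydrogen flanked by the enol ether oxygen and a methoxy group (both such positions are equivalent by symmetry) is the most acidic and best-coordinated site, as in 1,2,3,5-tetraalkoxybenzenes, and the aldehyde appears only when the lithium amino alkoxide collapses in the basic aqueous quench, which spares the enol ether.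

Step 4
Reactants: 7 2-{[1-(3,4-dimethoxyphenyl)ethenyl]oxy}-4,5,6-trimethoxybenzaldehyde
Product: 8 (2S)-2-(3,4-dimethoxyphenyl)-5,6,7-trimethoxy-2,3-dihydro-4H-chromen-4-one [(2S)-5,6,7,3',4'-pentamethoxyflavanone]
Conditions: [Rh(cod)Cl]2 (2.5 mol%), DTBM-SEGPHOS [5,5'-bis{bis(3,5-di-tert-butyl-4-methoxyphenyl)phosphino}-4,4'-bi-1,3-benzodioxole] (5.5 mol%, antipode that gives the (2S) ketone), NaB[3,5-(CF3)2C6H3]4 (6 mol%), dry degassed 1,4-dioxane, 70 °C
Reagents that add atoms: none
Why: Proposed new method: the cationic monovalent rhodium–bisphosphine complex should add oxidatively into the formyl C–H bond of 7 (the flanking methoxy group can hold the acyl hydride of trivalent rhodium as a five-membered chelate and so slow decarbonylation), the enol ether C=C then inserts into Rh–H with hydride going to the oxygen-bearing carbon, and C–C reductive elimination from the seven-membered acyl–alkyl rhodacycle joins the former formyl carbon (C4) to the former =CH2 carbon (C3). The closest known reaction type is the rhodium-catalysed enantioselective intramolecular hydroacylation of 1,1-disubstituted alkenes, shown for ortho-allylbenzaldehydes (six-membered benzo-fused ketones) and for N-(1-substituted vinyl)indole-2-carbaldehydes (heteroatom-bearing alkene, stereocentre next to the heteroatom), but not for aryl 1-arylvinyl ethers of salicylaldehydes. Ring C closes in a formal 6-endo-trig (anti-Markovnikov) hydroacylation. The C2 stereocentre is set under catalyst control, the C2-symmetric ligand choosing the enantioface of the prochiral enol ether in the hydride insertion. The step needs anti-Markovnikov regioselectivity over five-ring closure to a 2-methyl-2-arylbenzofuran-3-one, which the 1,1-disubstitution secures because the Markovnikov path would demand a tertiary alkyl rhodium and reductive elimination to a quaternary carbon while its hydride insertion is reversible; it also needs hydroacylation to outrun decarbonylation. Alkene isomerisation, the usual side path of allyl tethers, is impossible because the enol ether has no allylic hydrogen, and the neutral conditions leave the base-labile C2 centre of the flavanone intact.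

Compound list
1 | 3,4,5-trimethoxyphenol | COc1cc(O)cc(OC)c1OC | starting material
2 | 3,4-dimethoxybenzoyl chloride | COc1ccc(C(=O)Cl)cc1OC | starting material
3 | 3,4,5-trimethoxyphenyl 3,4-dimethoxybenzoate | COc1ccc(C(=O)Oc2cc(OC)c(OC)c(OC)c2)cc1OC | intermediate
4 | 1,2-dimethoxy-4-[1-(3,4,5-trimethoxyphenoxy)ethenyl]benzene (achiral enol ether) | C=C(Oc1cc(OC)c(OC)c(OC)c1)c1ccc(OC)c(OC)c1 | intermediate
5 | (2-{[1-(3,4-dimethoxyphenyl)ethenyl]oxy}-4,5,6-trimethoxyphenyl)lithium, formed in the flask and not isolated | [Li]c1c(OC(=C)c2ccc(OC)c(OC)c2)cc(OC)c(OC)c1OC | intermediate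
6 | lithium (dimethylamino)(2-{[1-(3,4-dimethoxyphenyl)ethenyl]oxy}-4,5,6-trimethoxyphenyl)methanolate, racemic at the carbinol carbon, formed in the flask and not isolated | [Li]OC(N(C)C)c1c(OC(=C)c2ccc(OC)c(OC)c2)cc(OC)c(OC)c1OC | intermediate
7 | 2-{[1-(3,4-dimethoxyphenyl)ethenyl]oxy}-4,5,6-trimethoxybenzaldehyde (achiral) | O=Cc1c(OC(=C)c2ccc(OC)c(OC)c2)cc(OC)c(OC)c1OC | intermediate
8 | (2S)-2-(3,4-dimethoxyphenyl)-5,6,7-trimethoxy-2,3-dihydro-4H-chromen-4-one [(2S)-5,6,7,3',4'-pentamethoxyflavanone] | COc1ccc([C@@H]2CC(=O)c3c(cc(OC)c(OC)c3OC)O2)cc1OC | target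

Total step count: 4. Longest linear sequence: 4 steps (from 1).

Steps most likely to fail

1. Step 4 (key step). The acyl rhodium hydride may decarbonylate, the hydride may insert in the opposite sense, the alkyl rhodium intermediate may lose aryloxide, or the enantioface discrimination may be weak at the doubly ortho-substituted aldehyde. The fallback sets out from 1 and comes back at 8, still closing ring C through the C3–C4 bond but with the stereocentre set beforehand. Ortho-formylation of 1 (MgCl2, Et3N, paraformaldehyde, MeCN, reflux) should give 2-hydroxy-4,5,6-trimethoxybenzaldehyde F1. Commercial 2-bromo-1-(3,4-dimethoxyphenyl)ethanone (BrCC(=O)c1ccc(OC)c(OC)c1) would be reduced by Corey–Bakshi–Shibata reduction (BH3·SMe2, (S)-1-methyl-3,3-diphenyltetrahydro-1H,3H-pyrrolo[1,2-c][1,3,2]oxazaborole, THF) to (S)-2-bromo-1-(3,4-dimethoxyphenyl)ethanol F2. Mitsunobu etherification of F1 with F2 (PPh3, DIAD, THF, 0 °C) should give, with inversion, (R)-2-[2-bromo-1-(3,4-dimethoxyphenyl)ethoxy]-4,5,6-trimethoxybenzaldehyde F3. Bu3SnH/AIBN (benzene, 80 °C, slow addition) would generate the primary alkyl radical, whose 6-exo-trig addition to the formyl C=O should give (2S)-2-(3,4-dimethoxyphenyl)-5,6,7-trimethoxychroman-4-ol F4 as a mixture at C4. Dess–Martin oxidation (CH2Cl2, NaHCO3, rt) then gives 8 under neutral conditions that do not touch C2.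

2. Step 3. The alkyllithium may add across the styrene-type double bond, or deprotonate the vinylic position with loss of aryloxide, instead of metalating ring A. The fallback sets out from 1 and comes back at 5, generating the aryllithium by halogen–metal exchange at low temperature. Bromination of 1 (NBS, MeCN, 0 °C) should give 2-bromo-3,4,5-trimethoxyphenol F5. Acylation with 2 (Et3N, 4-(dimethylamino)pyridine, CH2Cl2) gives 2-bromo-3,4,5-trimethoxyphenyl 3,4-dimethoxybenzoate F6, and Petasis methylenation (Cp2TiMe2, toluene, 70 °C) gives 2-bromo-1-{[1-(3,4-dimethoxyphenyl)ethenyl]oxy}-3,4,5-trimethoxybenzene F7. Bromine–lithium exchange (n-BuLi, THF, −78 °C, minutes) should then deliver 5 faster than any addition or deprotonation, and DMF and water carry it through 6 to 7 as in step 3.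

3. Step 2. Methylenation of the electron-rich aryl ester may stall, and the enol ether may hydrolyse or oligomerise under acid during isolation. The fallback sets out from 1 and comes back at 4, making the enol ether by etherification and elimination instead of carbonyl olefination. Reduction of 2-bromo-1-(3,4-dimethoxyphenyl)ethanone (NaBH4, MeOH, 0 °C) gives racemic 2-bromo-1-(3,4-dimethoxyphenyl)ethanol F8. Mitsunobu etherification with 1 (PPh3, DIAD, THF) should give racemic 5-[2-bromo-1-(3,4-dimethoxyphenyl)ethoxy]-1,2,3-trimethoxybenzene F9. Elimination of HBr through the benzylic, oxygen-bearing hydrogen (t-BuOK, THF, 0 °C to rt) gives 4.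

Further compounds
F1 | step 4 | 2-hydroxy-4,5,6-trimethoxybenzaldehyde | O=Cc1c(O)cc(OC)c(OC)c1OC
F2 | step 4 | (S)-2-bromo-1-(3,4-dimethoxyphenyl)ethanol | O[C@H](CBr)c1ccc(OC)c(OC)c1
F3 | step 4 | (R)-2-[2-bromo-1-(3,4-dimethoxyphenyl)ethoxy]-4,5,6-trimethoxybenzaldehyde | O=Cc1c(O[C@@H](CBr)c2ccc(OC)c(OC)c2)cc(OC)c(OC)c1OC
F4 | step 4 | (2S)-2-(3,4-dimethoxyphenyl)-5,6,7-trimethoxychroman-4-ol, mixture of C4 epimers | COc1ccc([C@@H]2CC(O)c3c(cc(OC)c(OC)c3OC)O2)cc1OC
F5 | step 3 | 2-bromo-3,4,5-trimethoxyphenol | COc1cc(O)c(Br)c(OC)c1OC
F6 | step 3 | 2-bromo-3,4,5-trimethoxyphenyl 3,4-dimethoxybenzoate | COc1ccc(C(=O)Oc2cc(OC)c(OC)c(OC)c2Br)cc1OC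
F7 | step 3 | 2-bromo-1-{[1-(3,4-dimethoxyphenyl)ethenyl]oxy}-3,4,5-trimethoxybenzene | C=C(Oc1cc(OC)c(OC)c(OC)c1Br)c1ccc(OC)c(OC)c1
F8 | step 2 | racemic 2-bromo-1-(3,4-dimethoxyphenyl)ethanol | OC(CBr)c1ccc(OC)c(OC)c1
F9 | step 2 | racemic 5-[2-bromo-1-(3,4-dimethoxyphenyl)ethoxy]-1,2,3-trimethoxybenzene | COc1cc(OC(CBr)c2ccc(OC)c(OC)c2)cc(OC)c1OC
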